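**Retrosynthetic overview**

1. Ring C rests on one feature: its lactone oxygen sits on a CMe2 carbon bonded to the β-carbon of the ring B ketone, and its carbonyl hangs on the α-carbon. Cutting C(β)–CMe2 and O–C(=O) leads back to propan-2-ol and spiro 2-methoxycarbonylcyclopentenone 18; the ring-fusion methyl is put on last.
2. Ring B: the enone ester comes from the spiro enone by α-iodination and methoxycarbonylation; the five-membered ring comes from ring-closing metathesis of an allyl and a 1-hydroxyallyl group on C3 of the ring A lactone.
3. Spiro centre: allylation, then acrolein aldol of the ring A lactone enolate; the second electrophile enters anti to the cis C5 and C6 substituents.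
4. Ring A (cis-5-isopropenyl-6-acyl δ-lactone): Nozaki–Hiyama union of an allylic chloride (Johnson–Claisen, then ene-type chlorination) with a D-valine-series α-silyloxy aldehyde; the silyloxy carbinol is the masked isobutyryl ketone.
5. Ring order: A, then B, then C.

Key step: step 13

Remark: methyl (2R)-2-hydroxy-3-methylbutanoate and the other numbered starting materials are taken as commercial; centres that are erased later (C3 in 11, the ring B carbinol in 13 to 15) are carried as epimer mixtures.

Step 1
Reactants: 1 2-methylbut-3-en-2-ol; 2 triethyl orthoacetate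
Product: 3 ethyl 5-methylhex-4-enoate
Conditions: EtCO2H (cat.), neat, 140 °C, EtOH distilled off
Reagents that add atoms: none
Why: Johnson–Claisen rearrangement of the tertiary allylic alcohol through the mixed ketene acetal gives the γ,δ-unsaturated ester with a prenyl-type alkene; no stereocentre is formed.

Step 2
Reactants: 3 ethyl 5-methylhex-4-enoate
Product: 4 ethyl 4-chloro-5-methylhex-5-enoate (racemic)
Conditions: N-chlorosuccinimide (1.1 equiv), PhSeCl (5 mol %), MeCN, 20 °C
Reagents that add atoms: N-chlorosuccinimide, O=C1CCC(=O)N1Cl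
Why: selenium-catalysed ene-type allylic chlorination shifts the double bond to the terminal position and places chlorine on the former alkene CH; the racemic centre is erased when the allyl metal forms in step 5.

Step 3
Reactants: 5 methyl (2R)-2-hydroxy-3-methylbutanoate
Product: 6 methyl (2R)-2-[(tert-butyldimethylsilyl)oxy]-3-methylbutanoate
Conditions: t-BuMe2SiCl, imidazole, DMF, 20 °C
Reagents that add atoms: tert-butyldimethylsilyl chloride, CC(C)(C)[Si](C)(C)Cl
Why: standard silylation of a secondary alcohol; the stereocentre is not touched.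

Step 4
Reactants: 6 methyl (2R)-2-[(tert-butyldimethylsilyl)oxy]-3-methylbutanoate
Product: 7 (2R)-2-[(tert-butyldimethylsilyl)oxy]-3-methylbutanal
Conditions: (i-Bu)2AlH (1.1 equiv), CH2Cl2, −78 °C; aq. potassium sodium tartrate
Reagents that add atoms: none
Why: partial ester reduction stops at the aluminium hemiacetal at low temperature; the α-silyloxy aldehyde is used crude so that the stereocentre is kept.

Step 5
Reactants: 4 ethyl 4-chloro-5-methylhex-5-enoate; 7 (2R)-2-[(tert-butyldimethylsilyl)oxy]-3-methylbutanal
Product: 9 (5S,6S)-6-[(1R)-1-[(tert-butyldimethylsilyl)oxy]-2-methylpropyl]-5-(prop-1-en-2-yl)oxan-2-one, via hydroxy ester 8 (not isolated)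
Conditions: CrCl2 (4 equiv), LiI (0.2 equiv), THF, 0 to 20 °C; then pyridinium p-toluenesulfonate (cat.), PhMe, 70 °C
Reagents that add atoms: none
Why: Nozaki–Hiyama allylation with divalent chromium: the allylchromium species reacts as its primary (E) form through a chair with the aldehyde substituent equatorial, which sets C5 and C6 anti (cis in the lactone), while Felkin–Anh attack anti to the silyloxy group of (R)-7 sets C6 as S; mild acid then closes the δ-lactone, and any minor diastereomer is removed at this stage.

Step 6
Reactants: 9 ring A lactone; 10 allyl bromide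
Product: 11 3-allyl derivative of 9, (5S,6S)-6-[(1R)-1-[(tert-butyldimethylsilyl)oxy]-2-methylpropyl]-3-(prop-2-en-1-yl)-5-(prop-1-en-2-yl)oxan-2-one (C3 epimers)
Conditions: LiN(i-Pr)2 (1.05 equiv), THF, −78 °C; allyl bromide, −78 to −30 °C
Reagents that add atoms: none
Why: C-alkylation of the kinetic lithium lactone enolate; the C3 configuration does not matter because this centre is planarised again in step 7.

Step 7
Reactants: 11 3-allyl lactone; 12 acrolein
Product: 13 (3S,5S,6S)-6-[(1R)-1-[(tert-butyldimethylsilyl)oxy]-2-methylpropyl]-3-(1-hydroxyprop-2-en-1-yl)-3-(prop-2-en-1-yl)-5-(prop-1-en-2-yl)oxan-2-one (allyl cis to isopropenyl; carbinol epimers)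
Conditions: LiN(i-Pr)2 (1.2 equiv), THF, −78 °C; acrolein, −78 °C, 10 min; AcOH quench at −78 °C
Reagents that add atoms: none
Why: aldol 1,2-addition of the tetrasubstituted lactone enolate to acrolein; the aldehyde approaches the enolate face anti to the cis C5 isopropenyl and C6 side chain, so the carbinol carbon ends trans and the allyl group cis to isopropenyl, which fixes the future spiro centre.

Step 8
Reactants: 13 aldol product
Product: 14 (8S,9S)-8-[(1R)-1-[(tert-butyldimethylsilyl)oxy]-2-methylpropyl]-1-hydroxy-9-(prop-1-en-2-yl)-7-oxaspiro[4.5]dec-2-en-6-one (ring B CH2 cis to isopropenyl; C1 epimers)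
Conditions: second-generation Grubbs catalyst (H2IMes)(PCy3)Cl2Ru=CHPh (5 mol %), CH2Cl2 (5 mM), 40 °C
Reagents that add atoms: none
Why: ring-closing metathesis of the two monosubstituted alkenes forms ring B with loss of ethylene; the 1,1-disubstituted isopropenyl group reacts too slowly to compete with five-membered ring closure.

Step 9
Reactants: 14 spiro cyclopentenol silyl ether
Product: 15 (8S,9S)-1-hydroxy-8-[(1R)-1-hydroxy-2-methylpropyl]-9-(prop-1-en-2-yl)-7-oxaspiro[4.5]dec-2-en-6-one (C1 epimers)
Conditions: HF·pyridine, THF/pyridine, 0 to 20 °C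
Reagents that add atoms: none
Why: fluoride-driven Si–O cleavage under buffered, non-basic conditions frees the hindered carbinol without lactone opening or acyl migration.

Step 10
Reactants: 15 diol
Product: 16 (8S,9S)-8-(2-methylpropanoyl)-9-(prop-1-en-2-yl)-7-oxaspiro[4.5]dec-2-ene-1,6-dione (spiro enone)
Conditions: Dess–Martin periodinane (3 equiv), CH2Cl2, 0 to 20 °C
Reagents that add atoms: none
Why: Dess–Martin oxidation turns the cyclopentenol into the enone and the side-chain carbinol into the isobutyryl ketone in one operation; both carbinol centres are erased, and C6, now α to a ketone, is not enolised under these non-basic conditions.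

Step 11
Reactants: 16 spiro enone
Product: 17 (8S,9S)-2-iodo-8-(2-methylpropanoyl)-9-(prop-1-en-2-yl)-7-oxaspiro[4.5]dec-2-ene-1,6-dione
Conditions: I2 (2 equiv), pyridine, CH2Cl2, 0 to 20 °C
Reagents that add atoms: iodine, II
Why: α-iodination of the enone by conjugate addition of pyridine, iodination of the enolate and elimination; the isolated alkene and the ketone α-positions are not activated under these conditions.

Step 12
Reactants: 17 α-iodo enone
Product: 18 methyl (8S,9S)-8-(2-methylpropanoyl)-1,6-dioxo-9-(prop-1-en-2-yl)-7-oxaspiro[4.5]dec-2-ene-2-carboxylate (spiro enone ester)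
Conditions: PdCl2(PPh3)2 (5 mol %), CO (1 atm), MeOH, i-Pr2NEt, DMF, 45 °C
Reagents that add atoms: carbon monoxide, [C-]#[O+]; methanol, CO
Why: palladium-catalysed methoxycarbonylation: zerovalent palladium inserts into the vinyl C–I bond, CO inserts, and methanolysis of the acylpalladium gives the doubly activated alkene.

Step 13
Reactants: 18 spiro enone ester; 19 propan-2-ol
Product: 21 nor-methyl β-keto lactone (rings A, B and C; ring C cis-fused, no ring-fusion methyl), via hydroxy keto ester 20 (not isolated)
Conditions: (Bu4N)4W10O32 (2 mol %), propan-2-ol/MeCN 1:1 (0.02 M), 390 nm LED, 20 °C, argon; then TsOH·H2O (5 mol %), PhMe, 50 °C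
Reagents that add atoms: none
Why: The excited decatungstate abstracts the carbinol hydrogen of propan-2-ol, the nucleophilic 2-hydroxyprop-2-yl radical adds to the unsubstituted β-carbon of the doubly activated alkene, and the stabilised 1,3-dicarbonyl radical is returned to the closed shell by back hydrogen transfer from the reduced polyoxometalate. The closest known reaction type is the photochemical Giese-type addition of alcohol-derived α-hydroxyalkyl radicals to enones and unsaturated esters with spontaneous γ-lactone formation. Ring C closes by 5-exo-trig attack of the tertiary hydroxyl on the methyl ester, once the acidic α-CH has equilibrated so that ester and carbinol are cis. The ring-fusion CH is set by radical approach on the ring B face syn to the flat ring A lactone carbonyl and anti to the ring A CH2 and its neighbouring isopropenyl group; the α-carbon is set thermodynamically, since only a cis-fused bicyclo[3.3.0] lactone can form. The step needs chemoselectivity for the electron-poor alkene over the isopropenyl group, which is polarity-mismatched with the nucleophilic radical, and over hydrogen abstraction from the substrate, which the large excess of propan-2-ol suppresses.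

Step 14
Reactants: 21 nor-methyl β-keto lactone
Product: 22 CNP0216954.1 (target)
Conditions: K2CO3 (1.5 equiv), MeI (5 equiv), acetone, 0 to 20 °C
Reagents that add atoms: iodomethane, CI
Why: C-methylation of the 1,3-dicarbonyl enolate, the only position acidic enough for K2CO3; the cis-fused bicycle allows the methyl group only in the cis-fused sense, which is the target configuration of the new quaternary centre.

**Compound list**

1 | 2-methylbut-3-en-2-ol | CC(C)(O)C=C | starting material
2 | triethyl orthoacetate | CCOC(C)(OCC)OCC | starting material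
3 | ethyl 5-methylhex-4-enoate | CCOC(=O)CCC=C(C)C | intermediate
4 | ethyl 4-chloro-5-methylhex-5-enoate (racemic) | CCOC(=O)CCC(Cl)C(C)=C | intermediate
5 | methyl (2R)-2-hydroxy-3-methylbutanoate | COC(=O)[C@H](O)C(C)C | starting material
6 | methyl (2R)-2-[(tert-butyldimethylsilyl)oxy]-3-methylbutanoate | COC(=O)[C@H](O[Si](C)(C)C(C)(C)C)C(C)C | intermediate
7 | (2R)-2-[(tert-butyldimethylsilyl)oxy]-3-methylbutanal | O=C[C@H](O[Si](C)(C)C(C)(C)C)C(C)C | intermediate
8 | ethyl (4S,5S,6R)-6-[(tert-butyldimethylsilyl)oxy]-5-hydroxy-7-methyl-4-(prop-1-en-2-yl)octanoate | C=C(C)[C@H](CCC(=O)OCC)[C@H](O)[C@H](O[Si](C)(C)C(C)(C)C)C(C)C | intermediate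
9 | (5S,6S)-6-[(1R)-1-[(tert-butyldimethylsilyl)oxy]-2-methylpropyl]-5-(prop-1-en-2-yl)oxan-2-one (ring A lactone, 5,6-cis) | C=C(C)[C@@H]1CCC(=O)O[C@@H]1[C@H](O[Si](C)(C)C(C)(C)C)C(C)C | intermediate
10 | allyl bromide | C=CCBr | starting material
11 | 3-allyl derivative of 9 (C3 epimers) | C=C(C)[C@@H]1CC(CC=C)C(=O)O[C@@H]1[C@H](O[Si](C)(C)C(C)(C)C)C(C)C | intermediate
12 | acrolein | C=CC=O | starting material
13 | (3S,5S,6S)-3-allyl-3-(1-hydroxyprop-2-en-1-yl) lactone (allyl cis to isopropenyl; carbinol epimers) | C=C(C)[C@@H]1C[C@](C(O)C=C)(CC=C)C(=O)O[C@@H]1[C@H](O[Si](C)(C)C(C)(C)C)C(C)C | intermediate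
14 | spiro cyclopentenol silyl ether (C1 epimers) | C=C(C)[C@@H]1C[C@]2(CC=CC2O)C(=O)O[C@@H]1[C@H](O[Si](C)(C)C(C)(C)C)C(C)C | intermediate
15 | spiro cyclopentenol diol (C1 epimers) | C=C(C)[C@@H]1C[C@]2(CC=CC2O)C(=O)O[C@@H]1[C@H](O)C(C)C | intermediate
16 | (8S,9S)-8-(2-methylpropanoyl)-9-(prop-1-en-2-yl)-7-oxaspiro[4.5]dec-2-ene-1,6-dione | C=C(C)[C@@H]1C[C@]2(CC=CC2=O)C(=O)O[C@@H]1C(=O)C(C)C | intermediate
17 | 2-iodo derivative of 16 | C=C(C)[C@@H]1C[C@]2(CC=C(I)C2=O)C(=O)O[C@@H]1C(=O)C(C)C | intermediate
18 | methyl (8S,9S)-8-(2-methylpropanoyl)-1,6-dioxo-9-(prop-1-en-2-yl)-7-oxaspiro[4.5]dec-2-ene-2-carboxylate | C=C(C)[C@@H]1C[C@]2(CC=C(C(=O)OC)C2=O)C(=O)O[C@@H]1C(=O)C(C)C | intermediate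
19 | propan-2-ol | CC(C)O | starting material
20 | hydroxy keto ester: 3-(2-hydroxypropan-2-yl) adduct of 18 (C2 epimers) | C=C(C)[C@@H]1C[C@]2(C[C@H](C(C)(C)O)C(C(=O)OC)C2=O)C(=O)O[C@@H]1C(=O)C(C)C | intermediate
21 | nor-methyl β-keto lactone | C=C(C)[C@@H]1C[C@]2(C[C@@H]3C(C)(C)OC(=O)[C@@H]3C2=O)C(=O)O[C@@H]1C(=O)C(C)C | intermediate
22 | CNP0216954.1 | C=C(C)[C@@H]1C[C@]2(C[C@@H]3C(C)(C)OC(=O)[C@]3(C)C2=O)C(=O)O[C@@H]1C(=O)C(C)C | target

**Step count:** 14 steps in total; longest linear sequence 12 steps (from 1 or from 5 to 22).

**Steps most likely to fail**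

Step 13. The tertiary radical may discriminate poorly between the two faces of ring B, because the bias acts across one CH2 from the spiro centre. The strongly reducing ketyl radical may also pass an electron to the doubly activated alkene instead of adding (net reduction), and the excited polyoxometalate may abstract allylic hydrogen from the substrate. The fallback sets out from 18 and returns at 21. The three-carbon unit is brought in as an O-silylated α-oxy radical by visible-light photoredox decarboxylation of 2-methyl-2-[(triethylsilyl)oxy]propanoic acid F1, made from 2-hydroxy-2-methylpropanoic acid with Et3SiCl and imidazole followed by mild hydrolysis of the silyl ester. With Ir[dF(CF3)ppy]2(dtbbpy)PF6 (1 mol %), K2HPO4, DMF and 450 nm light, the bulkier, non-reducing radical adds to 18; reduction of the adduct radical and protonation give the silyl ether adduct F2. HF·pyridine in THF then frees the tertiary alcohol, which lactonises to 21.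

Step 5. The α-silyloxy stereocentre may discriminate only modestly between the two aldehyde faces, and partial loss of the (E) geometry of the allylchromium species would give the syn isomer. The fallback sets out from 3 (with 7) and returns at 8, which lactonises to 9 as in step 5. SeO2 (cat.) with t-BuOOH in CH2Cl2 gives ethyl (4E)-6-hydroxy-5-methylhex-4-enoate F3. Borylation with B2pin2 and [Pd(MeCN)4](BF4)2 (cat.) in DMSO/MeOH gives the (E)-allylboronate, ethyl (4E)-5-methyl-6-(4,4,5,5-tetramethyl-1,3,2-dioxaborolan-2-yl)hex-4-enoate F4. F4 adds to 7 in PhMe at −30 °C under catalysis by the chiral phosphoric acid TRIP, the antipode being chosen so that catalyst and Felkin preference reinforce each other. The closed chair keeps the anti relationship and the catalyst adds face control.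

Step 7. The hindered tetrasubstituted enolate may add to acrolein in the conjugate sense, or the aldolate may revert before the quench. The fallback sets out from 11 and returns at 13. The same enolate (LiN(i-Pr)2, THF, −78 °C) is C-formylated with 2,2,2-trifluoroethyl formate, again anti to the ring substituents, to give the non-enolisable 3-allyl-3-formyl lactone F5. CH2=CHMgBr (THF, −78 °C) then adds to the aldehyde and gives 13.

**Further compounds**

F1 | step 13 | 2-methyl-2-[(triethylsilyl)oxy]propanoic acid | CC[Si](CC)(CC)OC(C)(C)C(=O)O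
F2 | step 13 | silyl ether adduct (triethylsilyl ether of 20) | C=C(C)[C@@H]1C[C@]2(C[C@H](C(C)(C)O[Si](CC)(CC)CC)C(C(=O)OC)C2=O)C(=O)O[C@@H]1C(=O)C(C)C
F3 | step 5 | ethyl (4E)-6-hydroxy-5-methylhex-4-enoate | CCOC(=O)CC/C=C(\C)CO
F4 | step 5 | ethyl (4E)-5-methyl-6-(4,4,5,5-tetramethyl-1,3,2-dioxaborolan-2-yl)hex-4-enoate | CCOC(=O)CC/C=C(\C)CB1OC(C)(C)C(C)(C)O1
F5 | step 7 | 3-allyl-3-formyl lactone (formyl trans to isopropenyl) | C=C(C)[C@@H]1C[C@](C=O)(CC=C)C(=O)O[C@@H]1[C@H](O[Si](C)(C)C(C)(C)C)C(C)C
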